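## Retrosynthetic overview

1. 15-Keto-PGF2α ⇒ C13 aldehyde + dimethyl (2-oxoheptyl)phosphonate (HWE, E-enone). This is the last step, so the enone never meets a hydride reagent.
2. C13 aldehyde ⇒ triol acid (primary-selective oxidation) ⇒ lactol + C1–C5 ylide (Z-Wittig) ⇒ Corey lactone diacetate (i-Bu2AlH).
3. Corey lactone diacetate ⇒ Prins addition of CH2O/AcOH across the alkene of (1S,5R)-2-oxabicyclo[3.3.0]oct-6-en-3-one (sets C12 and C11).
4. Ene-lactone ⇒ Johnson–Claisen [3,3] rearrangement of (1R,4S)-cis-4-acetoxy-2-cyclopenten-1-ol with triethyl orthoacetate (key C8–C7 bond; C–O chirality transferred to C8), then lactonisation onto the C9 oxygen.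
5. Ring order: the cyclopentane is bought. The γ-lactone is the only ring made; it closes in step 1, directs the Prins step, and is opened again by reduction and Wittig.

Assumption: monoacetate 1 is bought as the single enantiomer (catalogue compound); paraformaldehyde 7 is written as its monomer.

## Route

Step 1 (one pot, two stages)
Reactants: 1 (1R,4S)-cis-4-acetoxy-2-cyclopenten-1-ol; 2 triethyl orthoacetate
Product: 6 (1S,5R)-2-oxabicyclo[3.3.0]oct-6-en-3-one, via ketene acetal 3 (not isolated), via Claisen ester 4 (not isolated), via hydroxy ester 5 (not isolated)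
Conditions: MeC(OEt)3 (6 equiv), EtCO2H (5 mol%), 140 °C, EtOH distilled off; then EtOH, NaOEt (0.3 equiv), rt; Amberlyst 15 (H+ form), concentrate, distil
Reagents that add atoms: none
Why: Johnson–Claisen [3,3]-sigmatropic rearrangement: the ketene acetal on the free hydroxyl delivers C7 suprafacially to the far alkene carbon on the face of the breaking C–O bond, cis to the acetoxy group, so the bought carbinol centre is traded for C8 (R) with C9 (S) untouched; ethoxide-catalysed transesterification then removes the acetate and closes the cis-fused γ-lactone.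

Step 2
Reactants: 6 (1S,5R)-2-oxabicyclo[3.3.0]oct-6-en-3-one; 7 paraformaldehyde
Product: 8 (3aR,4S,5R,6aS)-4-(acetoxymethyl)-2-oxohexahydro-2H-cyclopenta[b]furan-5-yl acetate (Corey lactone diacetate)
Conditions: (CH2O)n (3 equiv), H2SO4 (1.2 equiv), AcOH, 80 °C
Reagents that add atoms: acetic acid, CC(=O)O
Why: Prins reaction: protonated formaldehyde attacks the alkene carbon next to the ring fusion from the convex face and acetic acid captures the cation at the neighbouring carbon from the opposite face (anti addition), the established outcome for this lactone, which sets C12 and C11 under control of C8/C9.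

Step 3
Reactants: 8 Corey lactone diacetate
Product: 9 (3aR,4S,5R,6aS)-4-(hydroxymethyl)hexahydro-2H-cyclopenta[b]furan-2,5-diol (lactol, anomer mixture)
Conditions: i-Bu2AlH (4.5 equiv), CH2Cl2, −78 °C; MeOH at −78 °C, then aq. KNaC4H4O6 (potassium sodium tartrate), rt
Reagents that add atoms: none
Why: Hydride reduction with i-Bu2AlH at −78 °C stops at the aluminium lactolate (lactone to lactol) and cleaves both acetates reductively at the acyl carbon, so no stereocentre is touched.

Step 4
Reactants: 9 lactol; 10 (4-carboxybutyl)triphenylphosphonium bromide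
Product: 12 (5Z)-7-[(1R,2S,3R,5S)-3,5-dihydroxy-2-(hydroxymethyl)cyclopentyl]hept-5-enoic acid, via phosphorus ylide 11 (not isolated)
Conditions: 10 (4 equiv), KOtBu (8 equiv), THF, 0 °C; then 9, 0 °C to rt; aq. HCl to pH 4
Reagents that add atoms: none
Why: Wittig olefination of the open hydroxy-aldehyde form of the lactol with a non-stabilised ylide under lithium-free conditions gives the Z alkene through the kinetically favoured cis-oxaphosphetane; the excess of base and ylide covers the free OH groups.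

Step 5
Reactants: 12 triol acid
Product: 13 (5Z)-7-[(1R,2R,3R,5S)-2-formyl-3,5-dihydroxycyclopentyl]hept-5-enoic acid
Conditions: TEMPO (0.2 equiv), PhI(OAc)2 (1.15 equiv), MeCN/CH2Cl2 (dry), 0 °C to rt; used crude
Reagents that add atoms: none
Why: Oxoammonium (TEMPO/PhI(OAc)2) oxidation is strongly selective for the unhindered primary alcohol over the two secondary ones and stops at the aldehyde without water; C12 already carries its substituent trans to both neighbours, so it has no drive to epimerise.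

Step 6
Reactants: 13 aldehyde; 14 dimethyl (2-oxoheptyl)phosphonate
Product: 16 (5Z,13E)-9α,11α-dihydroxy-15-oxoprosta-5,13-dien-1-oic acid (15-keto-PGF2α), via lithiated phosphonate 15 (not isolated)
Conditions: 14 (1.5 equiv), LiCl (3 equiv), i-Pr2NEt (3.5 equiv), MeCN, 0 °C to rt; aq. HCl to pH 4
Reagents that add atoms: none
Why: Horner–Wadsworth–Emmons olefination under Masamune–Roush conditions gives the E-enone from the stabilised β-ketophosphonate anion, and the weak amine base tolerates the free hydroxyls, the carboxylate and the β-hydroxy aldehyde.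

## Compound list

1 | (1R,4S)-cis-4-acetoxy-2-cyclopenten-1-ol [(1S,4R)-4-hydroxycyclopent-2-en-1-yl acetate] | O[C@@H]1C[C@H](OC(C)=O)C=C1 | starting material
2 | triethyl orthoacetate | CC(OCC)(OCC)OCC | starting material
3 | (1S,4R)-4-[(1-ethoxyethenyl)oxy]cyclopent-2-en-1-yl acetate (ketene acetal) | C=C(OCC)O[C@@H]1C[C@H](OC(C)=O)C=C1 | intermediate
4 | ethyl 2-[(1R,5S)-5-acetoxycyclopent-2-en-1-yl]acetate | CCOC(=O)C[C@@H]1C=CC[C@@H]1OC(C)=O | intermediate
5 | ethyl 2-[(1R,5S)-5-hydroxycyclopent-2-en-1-yl]acetate | CCOC(=O)C[C@@H]1C=CC[C@@H]1O | intermediate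
6 | (1S,5R)-2-oxabicyclo[3.3.0]oct-6-en-3-one (cis-fused) | O=C1C[C@@H]2C=CC[C@@H]2O1 | intermediate
7 | paraformaldehyde (formaldehyde source) | C=O | starting material
8 | (3aR,4S,5R,6aS)-4-(acetoxymethyl)-2-oxohexahydro-2H-cyclopenta[b]furan-5-yl acetate | CC(=O)OC[C@@H]1[C@H]2CC(=O)O[C@H]2C[C@H]1OC(C)=O | intermediate
9 | (3aR,4S,5R,6aS)-4-(hydroxymethyl)hexahydro-2H-cyclopenta[b]furan-2,5-diol (anomers) | OC[C@@H]1[C@H]2CC(O)O[C@H]2C[C@H]1O | intermediate
10 | (4-carboxybutyl)triphenylphosphonium bromide | OC(=O)CCCC[P+](c1ccccc1)(c1ccccc1)c1ccccc1.[Br-] | starting material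
11 | potassium 5-(triphenylphosphoranylidene)pentanoate | [K+].[O-]C(=O)CCCC=P(c1ccccc1)(c1ccccc1)c1ccccc1 | intermediate
12 | (5Z)-7-[(1R,2S,3R,5S)-3,5-dihydroxy-2-(hydroxymethyl)cyclopentyl]hept-5-enoic acid | OC[C@@H]1[C@@H](C/C=C\CCCC(=O)O)[C@@H](O)C[C@H]1O | intermediate
13 | (5Z)-7-[(1R,2R,3R,5S)-2-formyl-3,5-dihydroxycyclopentyl]hept-5-enoic acid | O=C[C@@H]1[C@@H](C/C=C\CCCC(=O)O)[C@@H](O)C[C@H]1O | intermediate
14 | dimethyl (2-oxoheptyl)phosphonate | CCCCCC(=O)CP(=O)(OC)OC | starting material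
15 | lithium salt of dimethyl (2-oxoheptyl)phosphonate | [Li+].CCCCCC(=O)[CH-]P(=O)(OC)OC | intermediate
16 | 15-keto-PGF2α, (5Z)-7-[(1R,2R,3R,5S)-3,5-dihydroxy-2-[(1E)-3-oxooct-1-en-1-yl]cyclopentyl]hept-5-enoic acid | CCCCCC(=O)/C=C/[C@@H]1[C@@H](C/C=C\CCCC(=O)O)[C@@H](O)C[C@H]1O | target

## Step count and risks

Total step count: 6. Longest linear sequence: 6 steps (1 to 16).

The three steps most likely to fail are 3, 5 and 6.

**Step 3** (global i-Bu2AlH reduction of the diacetate). The risks are over-reduction with the large hydride excess and loss of the very polar tetra-ol 9 in the aluminium work-up. The fallback sets out from 8 and comes back at 12, using protected, chromatographable intermediates. NaOMe (cat.) in MeOH followed by acidic resin gives Corey lactone diol F1. TBSCl and imidazole in DMF give the bis-silyl ether F2. i-Bu2AlH (1.2 equiv) in toluene at −78 °C gives the lipophilic lactol F3. Wittig reaction with ylide 11 (2.5 equiv) gives the silylated hydroxy acid F4. Aqueous HF in MeCN removes both silyl groups and delivers 12. This also bypasses the Wittig step on the unprotected lactol.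

**Step 5** (primary-selective oxidation of a triol acid). The risks are competing oxidation of a secondary hydroxyl and dehydration of the β-hydroxy aldehyde. The fallback sets out from 12 and comes back at 16, replacing chemoselectivity by protection. Excess Et3SiCl and imidazole, with an aqueous work-up that hydrolyses the silyl ester, give the tris-silyl ether acid F5. AcOH/THF/H2O at 0 °C cleaves only the primary silyl ether to give the primary alcohol F6. Dess–Martin periodinane with NaHCO3 gives the protected aldehyde F7. HWE reaction with 14 (LiCl, i-Pr2NEt) gives the bis-silyl enone F8. AcOH/THF/H2O at rt removes the two silyl groups to give 16.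

**Step 6** (HWE on an unprotected hydroxy aldehyde that also carries a carboxylate). The risks are poor conversion of the salt and base-induced elimination. The fallback sets out from 8 and comes back at 16. It installs the lower chain first on the compact lactone and carries C15 as a carbinol. Methanolysis as above gives Corey lactone diol F1. TEMPO/PhI(OAc)2 gives the hydroxy aldehyde lactone F9. HWE reaction with 14 gives the enone lactone F10. Excess i-Bu2AlH at −78 °C reduces the lactone to the lactol and the enone to the allylic alcohol, giving F11 as a C15 epimer mixture. Wittig reaction with ylide 11 gives the 15-epimeric trihydroxy acid mixture F12 (PGF2α and 15-epi-PGF2α). DDQ in dioxane at rt (or MnO2) oxidises only the allylic 15-hydroxyl, so both epimers converge on 16.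

## Further compounds

F1 | step 3 | (3aR,4S,5R,6aS)-5-hydroxy-4-(hydroxymethyl)hexahydro-2H-cyclopenta[b]furan-2-one (Corey lactone diol) | OC[C@@H]1[C@H]2CC(=O)O[C@H]2C[C@H]1O
F2 | step 3 | (3aR,4S,5R,6aS)-5-(tert-butyldimethylsilyloxy)-4-[(tert-butyldimethylsilyloxy)methyl]hexahydro-2H-cyclopenta[b]furan-2-one | CC(C)(C)[Si](C)(C)OC[C@@H]1[C@H]2CC(=O)O[C@H]2C[C@H]1O[Si](C)(C)C(C)(C)C
F3 | step 3 | (3aR,4S,5R,6aS)-5-(tert-butyldimethylsilyloxy)-4-[(tert-butyldimethylsilyloxy)methyl]hexahydro-2H-cyclopenta[b]furan-2-ol (anomers) | CC(C)(C)[Si](C)(C)OC[C@@H]1[C@H]2CC(O)O[C@H]2C[C@H]1O[Si](C)(C)C(C)(C)C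
F4 | step 3 | (5Z)-7-[(1R,2S,3R,5S)-3-(tert-butyldimethylsilyloxy)-2-[(tert-butyldimethylsilyloxy)methyl]-5-hydroxycyclopentyl]hept-5-enoic acid | CC(C)(C)[Si](C)(C)OC[C@@H]1[C@@H](C/C=C\CCCC(=O)O)[C@@H](O)C[C@H]1O[Si](C)(C)C(C)(C)C
F5 | step 5 | (5Z)-7-[(1R,2S,3R,5S)-3,5-bis(triethylsilyloxy)-2-[(triethylsilyloxy)methyl]cyclopentyl]hept-5-enoic acid | CC[Si](CC)(CC)OC[C@@H]1[C@@H](C/C=C\CCCC(=O)O)[C@@H](O[Si](CC)(CC)CC)C[C@H]1O[Si](CC)(CC)CC
F6 | step 5 | (5Z)-7-[(1R,2S,3R,5S)-2-(hydroxymethyl)-3,5-bis(triethylsilyloxy)cyclopentyl]hept-5-enoic acid | OC[C@@H]1[C@@H](C/C=C\CCCC(=O)O)[C@@H](O[Si](CC)(CC)CC)C[C@H]1O[Si](CC)(CC)CC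
F7 | step 5 | (5Z)-7-[(1R,2R,3R,5S)-2-formyl-3,5-bis(triethylsilyloxy)cyclopentyl]hept-5-enoic acid | O=C[C@@H]1[C@@H](C/C=C\CCCC(=O)O)[C@@H](O[Si](CC)(CC)CC)C[C@H]1O[Si](CC)(CC)CC
F8 | step 5 | 9,11-bis-O-(triethylsilyl)-15-keto-PGF2α | CCCCCC(=O)/C=C/[C@@H]1[C@@H](C/C=C\CCCC(=O)O)[C@@H](O[Si](CC)(CC)CC)C[C@H]1O[Si](CC)(CC)CC
F9 | step 6 | (3aR,4R,5R,6aS)-5-hydroxy-2-oxohexahydro-2H-cyclopenta[b]furan-4-carbaldehyde | O=C[C@@H]1[C@H]2CC(=O)O[C@H]2C[C@H]1O
F10 | step 6 | (3aR,4R,5R,6aS)-5-hydroxy-4-[(1E)-3-oxooct-1-en-1-yl]hexahydro-2H-cyclopenta[b]furan-2-one | CCCCCC(=O)/C=C/[C@@H]1[C@H]2CC(=O)O[C@H]2C[C@H]1O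
F11 | step 6 | (3aR,4R,5R,6aS)-4-[(1E)-3-hydroxyoct-1-en-1-yl]hexahydro-2H-cyclopenta[b]furan-2,5-diol (C15 epimers, anomers) | CCCCCC(O)/C=C/[C@@H]1[C@H]2CC(O)O[C@H]2C[C@H]1O
F12 | step 6 | (5Z,13E)-9α,11α,15-trihydroxyprosta-5,13-dien-1-oic acid (PGF2α and its 15-epimer) | CCCCCC(O)/C=C/[C@@H]1[C@@H](C/C=C\CCCC(=O)O)[C@@H](O)C[C@H]1O
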